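**Plan**
1. Late-stage cuts: the C3a aldehyde is unmasked last by glycol cleavage, the (Z)-butenediol arm comes from a butenolide joined to a C1 vinyl group by B-alkyl Suzuki coupling, and the C4 hydroxyl comes from the C5=C6 enone.
2. Core cuts: the bicycle is opened at the ring-fusion bond C3a–C8a and at C5–C6. C3a–C4(O)–C5 is a masked vinyl carbenoid (a propargylic acetate) and C6–C7–C8–C8a is a butadiene.
3. Forward: the chain is built from dimethyl malonate, crotonaldehyde, propynal and acetaldehyde (steps 1–5). One gold-catalysed cascade then closes the five-membered ring by cyclopropanation and the seven-membered ring by divinylcyclopropane (Cope) rearrangement.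
4. Stereochemistry: C2 from an organocatalytic Michael addition; C8a from C2 in the cyclopropanation; C3a from an aldol on the face of H-8a; C1 from a lactonisation that tells the two malonate esters apart; C4 from a hydroxyl-directed reduction; the Z alkene from the butenolide ring.

Key step: step 6

Remarks:
- Locants are azulene locants of the target: C1 (quaternary, CH2OH and side chain), C2 (CHMe), C3, C3a (formyl-bearing), C4 (carbinol), C5(Me)=C6, C7, C8, C8a.
- Propynal and 3-bromofuran-2(5H)-one are taken as catalogue reagents.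
- The acetoxy carbon of 10, C5 of 12–18 and the carbinol carbon made in step 8 are formed as epimer mixtures. Each is erased later (steps 6, 9 and 16) and is left unassigned in names and SMILES.

**Route**

Step 1
Reactants: 1 dimethyl malonate; 2 (E)-but-2-enal
Product: 3 dimethyl 2-[(2R)-4-oxobutan-2-yl]malonate
Conditions: (S)-2-[diphenyl(trimethylsilyloxy)methyl]pyrrolidine (10 mol%), PhCO2H (10 mol%), EtOH, 0 °C to rt
Reagents that add atoms: none
Why: Iminium-catalysed asymmetric Michael addition; the (S)-diarylprolinol silyl ether shields one face of the E-iminium ion, so malonate should add to the β-carbon to give the (R) methyl-bearing centre (future C2).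

Step 2
Reactants: 3 dimethyl 2-[(2R)-4-oxobutan-2-yl]malonate
Product: 4 dimethyl 2-[(2R)-pent-4-yn-2-yl]malonate
Conditions: dimethyl (1-diazo-2-oxopropyl)phosphonate (1.3 equiv), K2CO3 (2 equiv), MeOH, 0 °C to rt
Reagents that add atoms: dimethyl (1-diazo-2-oxopropyl)phosphonate, CC(=O)C(=[N+]=[N-])P(=O)(OC)OC
Why: Ohira–Bestmann homologation should turn the aldehyde into the terminal alkyne under carbonate conditions that leave the β-stereocentre and the malonate untouched.

Step 3
Reactants: 4 dimethyl 2-[(2R)-pent-4-yn-2-yl]malonate; 5 propynal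
Product: 6 dimethyl 2-[(1E)-3-oxoprop-1-enyl]-2-[(2R)-pent-4-yn-2-yl]malonate
Conditions: 5 (1.5 equiv, slow addition), Cs2CO3 (10 mol%), THF, −20 to 0 °C
Reagents that add atoms: none
Why: Base-catalysed Michael addition of the tertiary malonate carbanion to the ynal should give the γ,γ-disubstituted enal, which settles as the E isomer, and so places the first alkene of the diene on the quaternary carbon (future C1).

Step 4
Reactants: 6 dimethyl 2-[(1E)-3-oxoprop-1-enyl]-2-[(2R)-pent-4-yn-2-yl]malonate
Product: 7 dimethyl 2-[(1E)-buta-1,3-dienyl]-2-[(2R)-pent-4-yn-2-yl]malonate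
Conditions: Ph3PCH3Br (1.3 equiv), KN(SiMe3)2 (1.25 equiv), THF, −78 to 0 °C
Reagents that add atoms: methyltriphenylphosphonium bromide, C[P+](c1ccccc1)(c1ccccc1)c1ccccc1.[Br-]
Why: Wittig methylenation of the non-enolisable enal should give the (E)-1-substituted butadiene without attack on the hindered esters.

Step 5
Reactants: 7 dimethyl 2-[(1E)-buta-1,3-dienyl]-2-[(2R)-pent-4-yn-2-yl]malonate; 8 acetaldehyde
Product: 10 dimethyl 2-[(2R)-6-acetoxyhept-4-yn-2-yl]-2-[(1E)-buta-1,3-dienyl]malonate (both epimers at the acetoxy carbon), via lithium alkoxide 9 (not isolated)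
Conditions: LiN(SiMe3)2 (1.1 equiv), THF, −78 °C; 8 (2 equiv); then Ac2O (2 equiv), −78 °C to rt
Reagents that add atoms: acetic anhydride, CC(=O)OC(C)=O
Why: Acetylide 1,2-addition to acetaldehyde and O-acetylation of the alkoxide in the same flask should give the secondary propargylic acetate; the new carbinol centre is inconsequential.

Step 6
Reactants: 10 dimethyl 2-[(2R)-6-acetoxyhept-4-yn-2-yl]-2-[(1E)-buta-1,3-dienyl]malonate
Product: 12 dimethyl (2R,8aS)-4-acetoxy-2,5-dimethyl-2,3,5,6-tetrahydroazulene-1,1(8aH)-dicarboxylate, via cis-divinylcyclopropane 11 (not isolated)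
Conditions: Ph3PAuNTf2 (3 mol%), CH2Cl2, 0 °C to rt, then 40 °C
Reagents that add atoms: none
Why: Monovalent gold activates the alkyne, the acetate migrates 1,2 through a dioxolenium ion to a vinyl gold carbenoid at the future C3a (cyclisation before migration leads to the same product), and the carbenoid cyclopropanates the proximal E alkene of the diene in a 5-exo sense, which closes the cyclopentane and forms the C3a–C8a bond; the cis-divinylcyclopropane 11 (the E alkene puts the vinyl group cis to the acetoxyalkenyl group) then undergoes a strain-releasing boat-type Cope [3,3] rearrangement that forms the C5–C6 bond and closes the seven-membered ring by 3→7 ring expansion. The closest known reaction type is the gold- or platinum-catalysed acyloxy migration/cyclopropanation/divinylcyclopropane rearrangement of propargyl esters with dienes, a formal (4+3) annulation also known in tethered form for hydroazulenes. The structural feature that permits it is that the oxygenated C4 with its neighbours C3a and C5 is a three-carbon vinyl carbenoid equivalent and C6–C7–C8–C8a is a diene, joined by the three-atom tether C1–C2–C3. The only lasting new stereocentre, C8a, is set in the cyclopropanation by the C2 methyl group: in a chair-like 5-exo transition state with that methyl pseudo-equatorial the new C8a–C8 branch should lie cis to it, while C5 follows from the Z enol acetate and the boat geometry and is erased in step 9. The step needs chemoselectivity for the 1,2-shift/cyclopropanation channel over the 1,3-shift to the allenyl acetate and over (4+2)-type closure, which fast 5-exo capture through the short tether and the secondary acetate should secure. Regiochemistry is built in, because the carbenoid carbon becomes the enol acetate carbon C3a and so marks C3a for step 8.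

Step 7
Reactants: 12 dimethyl (2R,8aS)-4-acetoxy-2,5-dimethyl-2,3,5,6-tetrahydroazulene-1,1(8aH)-dicarboxylate
Product: 13 dimethyl (2R,8aS)-4-acetoxy-2,5-dimethyl-2,3,5,6,7,8-hexahydroazulene-1,1(8aH)-dicarboxylate
Conditions: H2 (1 atm), RhCl(PPh3)3 (5 mol%), benzene, rt
Reagents that add atoms: none
Why: Homogeneous catalytic hydrogenation should saturate only the cis-disubstituted C7=C8 alkene, the tetrasubstituted enol acetate being inert.

Step 8
Reactants: 13 dimethyl (2R,8aS)-4-acetoxy-2,5-dimethyl-2,3,5,6,7,8-hexahydroazulene-1,1(8aH)-dicarboxylate; 14 (R)-2,2-dimethyl-1,3-dioxolane-4-carbaldehyde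
Product: 17 bridged keto lactone (C4 ketone; δ-lactone from the new C3a carbinol carbon to the C1 carboxyl on the H-8a face; remaining C1 methyl ester on the C2-methyl face), via lithium enolate 15 (not isolated), via aldol adduct 16 (not isolated)
Conditions: MeLi (2.05 equiv), THF, −78 to −20 °C; 14 (1.5 equiv), −78 °C; warm to rt; aq NH4Cl
Reagents that add atoms: none
Why: Methyllithium cleaves the enol acetate to the regiodefined enolate, the aldol addition should take place on the face of C3a that carries H-8a (cis ring fusion, electrophile anti to the C8 ring bond), and the alkoxide can lactonise only with the cis C1 ester, which differentiates the two esters.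

Step 9
Reactants: 17 bridged keto lactone
Product: 19 bridged enone lactone (C5=C6 enone), via trimethylsilyl enol ether 18 (not isolated)
Conditions: LiN(iPr)2 (1.2 equiv), Me3SiCl (1.5 equiv), THF, −78 °C; then Pd(OAc)2 (1.1 equiv), MeCN, rt
Reagents that add atoms: none
Why: Saegusa–Ito oxidation; the ketone can enolise only towards C5, and β-hydride elimination from the palladium enolate should give the endocyclic trisubstituted enone.

Step 10
Reactants: 19 bridged enone lactone
Product: 20 lactol allylic alcohol (C4 epimers and lactol anomers; C1 methyl ester retained)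
Conditions: iBu2AlH (2.3 equiv), CH2Cl2, −78 °C; aq KNaC4H4O6
Reagents that add atoms: none
Why: Hydride reduction at −78 °C should take the enone carbonyl (1,2) and the lactone (to the lactol), while the neopentyl methyl ester between the quaternary and the methyl-bearing carbon reacts more slowly.

Step 11
Reactants: 20 lactol allylic alcohol
Product: 21 C1-vinyl diol ester (C1 vinyl on the H-8a face; free C4 hydroxyl and free carbinol on the C3a side chain)
Conditions: Ph3PCH3Br (4 equiv), KOtBu (3.8 equiv), THF, 0 °C to rt
Reagents that add atoms: methyltriphenylphosphonium bromide, C[P+](c1ccccc1)(c1ccccc1)c1ccccc1.[Br-]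
Why: Wittig methylenation of the lactol through its open hydroxy aldehyde form should give the C1 vinyl group and free the C3a carbinol.

Step 12
Reactants: 21 C1-vinyl diol ester
Product: 22 β-hydroxy enone (C4 ketone conjugated to C5=C6)
Conditions: MnO2 (20 equiv), CH2Cl2, rt
Reagents that add atoms: none
Why: Allylic oxidation with MnO2 should take only the C4 alcohol, so both C4 epimers converge on one enone and the saturated carbinol stays.

Step 13
Reactants: 22 β-hydroxy enone
Product: 23 anti-diol (C4 hydroxyl trans to the C3a side chain, as in the target)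
Conditions: Me4NBH(OAc)3 (5 equiv), MeCN/AcOH (1:1), −20 °C to rt
Reagents that add atoms: none
Why: Evans–Saksena hydroxyl-directed reduction; the carbinol on the C3a side chain binds boron and delivers hydride to the face of the C4 carbonyl on which that side chain sits, so the new hydroxyl should be trans to it.

Step 14
Reactants: 23 anti-diol; 24 3-bromofuran-2(5H)-one
Product: 26 butenolide ester (C1 arm is 2-(2-oxo-2,5-dihydrofuran-3-yl)ethyl), via tris-boryl intermediate 25 (not isolated)
Conditions: 9-BBN-H (3.5 equiv), THF, 0 °C to rt; then 24 (1.5 equiv), PdCl2(dppf) (5 mol%), AsPh3 (10 mol%), Cs2CO3 (3 equiv), DMF/H2O, rt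
Reagents that add atoms: none
Why: Anti-Markovnikov hydroboration of the monosubstituted vinyl group (the trisubstituted ring alkene is inert to 9-BBN) followed by B-alkyl Suzuki–Miyaura coupling with the α-bromo butenolide should complete the carbon skeleton of the side chain.

Step 15
Reactants: 26 butenolide ester
Product: 27 pentaol acetonide
Conditions: iBu2AlH (10 equiv), CH2Cl2, −78 to 0 °C; aq KNaC4H4O6
Reagents that add atoms: none
Why: Hydride reduction should open the butenolide to the (Z)-2-alkylbut-2-ene-1,4-diol, whose geometry the ring has fixed, and reduce the methyl ester to the C1 hydroxymethyl group.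

Step 16
Reactants: 27 pentaol acetonide
Product: 29 (1R,2R,3aR,4R,8aR)-4-hydroxy-1-(hydroxymethyl)-1-[(3Z)-5-hydroxy-3-(hydroxymethyl)pent-3-enyl]-2,5-dimethyl-1,2,3,4,7,8-hexahydroazulene-3a(8aH)-carbaldehyde, via heptaol 28 (not isolated)
Conditions: AcOH/H2O (4:1), 40 °C; concentrate; then NaIO4 (2.5 equiv), THF/pH 7 phosphate buffer, 0 °C
Reagents that add atoms: none
Why: Acetal hydrolysis and periodate glycol cleavage; only the liberated vicinal triol can be cleaved (no other 1,2-diol is present), which should unveil the aldehyde on the quaternary C3a without touching the four other hydroxyl groups.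

**Compound list**
1 | dimethyl malonate | COC(=O)CC(=O)OC | starting material
2 | (E)-but-2-enal | C/C=C/C=O | starting material
3 | dimethyl 2-[(2R)-4-oxobutan-2-yl]malonate | O=CC[C@@H](C)C(C(=O)OC)C(=O)OC | intermediate
4 | dimethyl 2-[(2R)-pent-4-yn-2-yl]malonate | C#CC[C@@H](C)C(C(=O)OC)C(=O)OC | intermediate
5 | propynal | C#CC=O | starting material
6 | dimethyl 2-[(1E)-3-oxoprop-1-enyl]-2-[(2R)-pent-4-yn-2-yl]malonate | C#CC[C@@H](C)C(/C=C/C=O)(C(=O)OC)C(=O)OC | intermediate
7 | dimethyl 2-[(1E)-buta-1,3-dienyl]-2-[(2R)-pent-4-yn-2-yl]malonate | C#CC[C@@H](C)C(/C=C/C=C)(C(=O)OC)C(=O)OC | intermediate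
8 | acetaldehyde | CC=O | starting material
9 | lithium alkoxide of dimethyl 2-[(1E)-buta-1,3-dienyl]-2-[(2R)-6-hydroxyhept-4-yn-2-yl]malonate | CC([O-])C#CC[C@@H](C)C(/C=C/C=C)(C(=O)OC)C(=O)OC.[Li+] | intermediate
10 | dimethyl 2-[(2R)-6-acetoxyhept-4-yn-2-yl]-2-[(1E)-buta-1,3-dienyl]malonate | CC(OC(C)=O)C#CC[C@@H](C)C(/C=C/C=C)(C(=O)OC)C(=O)OC | intermediate
11 | dimethyl 5-[(1Z)-1-acetoxyprop-1-enyl]-3-methyl-6-vinylbicyclo[3.1.0]hexane-2,2-dicarboxylate (3-methyl on the face of the cyclopropane carbon; 6-vinyl cis to the 5-alkenyl group) | C/C=C(\OC(C)=O)[C@]12C[C@@H](C)C(C(=O)OC)(C(=O)OC)[C@H]1[C@@H]2C=C | intermediate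
12 | dimethyl (2R,8aS)-4-acetoxy-2,5-dimethyl-2,3,5,6-tetrahydroazulene-1,1(8aH)-dicarboxylate (2-methyl trans to H-8a) | CC1CC=C[C@H]2C(C[C@@H](C)C2(C(=O)OC)C(=O)OC)=C1OC(C)=O | intermediate
13 | dimethyl (2R,8aS)-4-acetoxy-2,5-dimethyl-2,3,5,6,7,8-hexahydroazulene-1,1(8aH)-dicarboxylate | CC1CCC[C@H]2C(C[C@@H](C)C2(C(=O)OC)C(=O)OC)=C1OC(C)=O | intermediate
14 | (R)-2,2-dimethyl-1,3-dioxolane-4-carbaldehyde | O=C[C@H]1COC(C)(C)O1 | starting material
15 | lithium C3a=C4 enolate of the hexahydroazulenone diester | CC1CCC[C@H]2C(C[C@@H](C)C2(C(=O)OC)C(=O)OC)=C1[O-].[Li+] | intermediate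
16 | aldol adduct: 4-oxo diester carrying at C3a, cis to H-8a, the hydroxy(2,2-dimethyl-1,3-dioxolan-4-yl)methyl group | CC1CCC[C@H]2[C@](C(O)[C@H]3COC(C)(C)O3)(C[C@@H](C)C2(C(=O)OC)C(=O)OC)C1=O | intermediate
17 | bridged keto lactone (lactone O–C(=O) from the C3a carbinol carbon to C1 on the H-8a face; C1 methyl ester cis to the C2 methyl) | CC1CCC[C@H]2[C@@]3(C([C@H]4COC(C)(C)O4)OC(=O)[C@@]2(C(=O)OC)[C@H](C)C3)C1=O | intermediate
18 | C4=C5 trimethylsilyl enol ether of 17 | CC=1CCC[C@H]2[C@@]3(C([C@H]4COC(C)(C)O4)OC(=O)[C@@]2(C(=O)OC)[C@H](C)C3)C=1O[Si](C)(C)C | intermediate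
19 | bridged enone lactone (4-oxo, C5=C6) | CC1=CCC[C@H]2[C@@]3(C([C@H]4COC(C)(C)O4)OC(=O)[C@@]2(C(=O)OC)[C@H](C)C3)C1=O | intermediate
20 | lactol allylic alcohol (4-hydroxy, C5=C6; bridged lactol; C1 methyl ester) | CC1=CCC[C@H]2[C@@]3(C([C@H]4COC(C)(C)O4)OC(O)[C@@]2(C(=O)OC)[C@H](C)C3)C1O | intermediate
21 | methyl ester of the C1-vinyl diol (vinyl cis to H-8a; CO2Me cis to the C2 methyl; C4 hydroxyl as epimers) | CC1=CCC[C@H]2[C@](C(O)[C@H]3COC(C)(C)O3)(C[C@@H](C)[C@]2(C(=O)OC)C=C)C1O | intermediate
22 | β-hydroxy enone (4-oxo, C5=C6, C1 vinyl, C1 methyl ester) | CC1=CCC[C@H]2[C@](C(O)[C@H]3COC(C)(C)O3)(C[C@@H](C)[C@]2(C(=O)OC)C=C)C1=O | intermediate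
23 | anti-diol (4R hydroxyl trans to the C3a side chain; C1 vinyl; C1 methyl ester) | CC1=CCC[C@H]2[C@](C(O)[C@H]3COC(C)(C)O3)(C[C@@H](C)[C@]2(C(=O)OC)C=C)[C@@H]1O | intermediate
24 | 3-bromofuran-2(5H)-one | O=C1OCC=C1Br | starting material
25 | B-alkyl-9-borabicyclononane of 23, both hydroxyls as 9-BBN borinates | CC1=CCC[C@H]2[C@](C(OB3C4CCCC3CCC4)[C@H]3COC(C)(C)O3)(C[C@@H](C)[C@]2(C(=O)OC)CCB3C4CCCC3CCC4)[C@@H]1OB2C3CCCC2CCC3 | intermediate
26 | butenolide ester (C1 arm 2-(2-oxo-2,5-dihydrofuran-3-yl)ethyl) | CC1=CCC[C@H]2[C@](C(O)[C@H]3COC(C)(C)O3)(C[C@@H](C)[C@]2(C(=O)OC)CCC3=CCOC3=O)[C@@H]1O | intermediate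
27 | pentaol acetonide (target skeleton with the C3a formyl group replaced by the hydroxy(2,2-dimethyl-1,3-dioxolan-4-yl)methyl group) | CC1=CCC[C@H]2[C@](C(O)[C@H]3COC(C)(C)O3)(C[C@@H](C)[C@]2(CO)CC/C(=C/CO)CO)[C@@H]1O | intermediate
28 | heptaol (C3a carries a 1,2,3-trihydroxypropyl group) | CC1=CCC[C@H]2[C@](C(O)[C@H](O)CO)(C[C@@H](C)[C@]2(CO)CC/C(=C/CO)CO)[C@@H]1O | intermediate
29 | (1R,2R,3aR,4R,8aR)-4-hydroxy-1-(hydroxymethyl)-1-[(3Z)-5-hydroxy-3-(hydroxymethyl)pent-3-enyl]-2,5-dimethyl-1,2,3,4,7,8-hexahydroazulene-3a(8aH)-carbaldehyde | CC1=CCC[C@H]2[C@](C=O)(C[C@@H](C)[C@]2(CO)CC/C(=C/CO)CO)[C@@H]1O | target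

**Summary**
Total step count: 16. Longest linear sequence: 16 steps (1 and 2 to 29).

**Steps most likely to fail**

Step 6. The propargylic acetate may be drawn into the 1,3-shift channel (allenyl acetate) or the cyclopropyl gold carbene may collapse in a (4+2) sense, and facial control by the C2 methyl group in the cyclopropanation may be weak. The fallback makes the same two bonds by a cationic cycloaddition. It sets out from 10: AgBF4 (5 mol%, CH2Cl2, rt) should give the allenyl acetate dimethyl 2-[(2R)-4-acetoxyhepta-4,5-dien-2-yl]-2-[(1E)-buta-1,3-dienyl]malonate F1 by 3,3-shift. PtCl2 (10 mol%, toluene, 80 °C) should then effect the allene–diene (4+3) cycloaddition through the metal-bound allyl cation, and the platinum carbene left at C4 should collapse by 1,2-acetoxy shift. The fallback comes back to the route at 12.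

Step 8. Proton transfer from the enolisable α-alkoxy aldehyde to the hindered tetrasubstituted lithium enolate, and reversal of the aldol before lactonisation, may return the C3a–H ketone. The fallback separates enolate formation from C–C bond formation and uses a Lewis acid aldol. It sets out from 13: MeLi then Me3SiCl gives the silyl enol ether dimethyl (2R,8aS)-2,5-dimethyl-4-(trimethylsilyloxy)-2,3,5,6,7,8-hexahydroazulene-1,1(8aH)-dicarboxylate F2. A Mukaiyama aldol addition of F2 to 14 (BF3·OEt2, CH2Cl2, −78 °C) should give 16 after work-up, which is lactonised with catalytic DBU. The fallback comes back to the route at 17.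

Step 14. Base-induced degradation of the α-bromo butenolide and protodeboronation of the alkylborane may outrun slow oxidative addition and transmetalation. The fallback carries the side chain as the regioisomeric β-substituted butenolide, reached from a far more reactive vinylogous acyl triflate. It sets out from 23 through the same borane 25, which is coupled with 5-oxo-2,5-dihydrofuran-3-yl trifluoromethanesulfonate F3 (from tetronic acid and Tf2O) using Pd(PPh3)4 and K3PO4 in dioxane at 60 °C. This should give the butenolide ester whose C1 arm is 2-(5-oxo-2,5-dihydrofuran-3-yl)ethyl F4. Reduction of F4 with iBu2AlH gives the same (Z)-diol and the C1 hydroxymethyl group. The fallback comes back to the route at 27.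

Further compounds
F1 | step 6 | dimethyl 2-[(2R)-4-acetoxyhepta-4,5-dien-2-yl]-2-[(1E)-buta-1,3-dienyl]malonate | CC=C=C(OC(C)=O)C[C@@H](C)C(/C=C/C=C)(C(=O)OC)C(=O)OC
F2 | step 8 | dimethyl (2R,8aS)-2,5-dimethyl-4-(trimethylsilyloxy)-2,3,5,6,7,8-hexahydroazulene-1,1(8aH)-dicarboxylate | CC1CCC[C@H]2C(C[C@@H](C)C2(C(=O)OC)C(=O)OC)=C1O[Si](C)(C)C
F3 | step 14 | 5-oxo-2,5-dihydrofuran-3-yl trifluoromethanesulfonate | O=C1OCC(OS(=O)(=O)C(F)(F)F)=C1
F4 | step 14 | butenolide ester with the C1 arm 2-(5-oxo-2,5-dihydrofuran-3-yl)ethyl | CC1=CCC[C@H]2[C@](C(O)[C@H]3COC(C)(C)O3)(C[C@@H](C)[C@]2(C(=O)OC)CCC3=CC(=O)OC3)[C@@H]1O
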